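## Structural features

The target is a bicyclic cembranoid. A fourteen-membered carbocycle (C1 to C14) is spanned between C10 and C14 by the unit C15(=O)–O, so a seven-membered α,β-unsaturated ε-lactone (C15, C10, C11, C12, C13, C14, O) shares the C10–C14 segment with the large ring. The carbocycle holds a conjugated diene C4=C5–C6=C7 with fully substituted termini (methyl on C4, isopropyl on C7). Along the ring path C3 is trans to C6 but C8 is cis to C5, a trans,cis diene (4E,6E,10Z in CIP terms, because isopropyl outranks C8). The only stereocentres are adjacent: C1 (R, secondary acetate) and C14 (S, fully substituted, methyl and lactone oxygen). Fragile groups are the diene (acid, oxidants, hydroboration, sigmatropic hydrogen shifts), the enoate (conjugate addition; a free O14 would add 5-exo to C11), the acetate beside a tertiary oxygen, and the ionisable tertiary C14–O bond. The real difficulty is a geometrically defined diene made of two trisubstituted alkenes inside a macrocycle, combined with macrocyclisation and esterification of a tertiary carbinol in a seven-membered ring. The key step uses the fact that C4 and C7 are the 1,4-termini of the diene: joined by a σ-bond they form a cyclobutene cis-fused to a twelve-membered ring, and thermal conrotatory opening turns cis fusion into the trans,cis pattern while both cyclobutene stereocentres vanish, so a racemic four-membered ring suffices.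

## Logic of the disconnections

31 ⇒ 30. The C4=C5 and C6=C7 π-bonds are exchanged for a C4–C7 σ-bond and a C5=C6 π-bond. This replaces a double-bond geometry problem by the relative configuration of a small ring and shrinks the macrocycle to twelve members. The forward step must be torquoselective and must run below the threshold of hydrogen shifts; the acetate is already present so nothing follows it.

30 ⇒ 29. The C10–C15 and C15–O bonds are cut together, removing the lactone carbonyl as a one-carbon unit. This avoids acylating the tertiary O14 with a bulky acid and leaves a bromine on C10, cis to C12, as the handle. The forward step must close a seven-membered ring onto a tertiary hydroxyl.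

29 ⇒ 28 ⇒ 26. With O14 masked as a silyl ether, the ring bond C9–C10 is cut. C9 becomes the terminus of a vinyl group on C7 (nucleophile by hydroboration) and C10 a 1,1-dibromoalkene carbon, whose bromine trans to C12 reacts first and so fixes the C10=C11 geometry. The forward step needs high dilution, site selectivity between two bromines and hydroboration of one alkene out of three.

26 ⇒ 25 ⇒ 24. C10=C11 is cut by a one-carbon olefination of a C11 aldehyde, and the aldehyde is stored as a methyl enol ether. The enol ether survives organolithium, borane and acylation conditions. Its release demands acid mild enough for the tertiary silyl ether.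

24 ⇒ 23 ⇒ 22 ⇒ 21. The acetate and the C1–H bond are removed and O14 is unmasked, leading to an α-hydroxy ketone. C1 is set by reagent control because the C14 centre (methyl versus chain) cannot discriminate the faces. The reduction needs the two flanks of the ketone to differ clearly in size, which the silylated quaternary C14 provides.

21 ⇒ 13 + 18. Cutting C1–C2 divides the molecule into a racemic cyclobutene half and an enantiopure half at a bond that needs no stereocontrol. The forward acylation must stop after one addition and tolerate the vinyl group.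

18 ⇒ 17 ⇒ 16 ⇒ 15 ⇒ 14. C11=C12 is cut, since 14 supplies only C1, C12, C13, C14 and the methyl, so C11 must be added by a one-carbon homologation. The dioxolanone of 15 protects O14 and activates C1 in one ring. The forward steps must distinguish the free carboxyl from the ring carbonyl.

13 ⇒ 12 ⇒ 10 ⇒ 9. The C2–I bond and then C8=C9 are cut, leading to a lactone in which C8 is the carbonyl and C2 carries the ring oxygen. The two arms of the cyclobutene are thus distinguished by oxidation state, not by sterics, and C2 comes for free. The forward methylenation must work on a hindered lactol.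

9 ⇒ 7 + 8. C4–C5 and C6–C7 are cut in a [2+2] sense. The six-membered lactone of 7 enforces cis fusion. The forward step is photochemical.

7 ⇒ 5 ⇒ 2 + 3, and 2 ⇒ 1. The C4–C7 bond, the one the key step later breaks, is cut as an aldol bond; lactonisation and dehydration restore the conjugated tetrasubstituted alkene. The dehydration must end in conjugation.

## Other disconnections considered

Alternative 1: The cuts are C7–C8 and C5–C6. In the forward step the alkylcopper from Grignard reagent A4 and CuBr·SMe2 adds syn across 3-methylbut-1-yne A3; the alkenylmetal is passed to zinc with ZnBr2 and coupled with alkenyl iodide A2 under Pd(PPh3)4 to give open-chain diene A1. In its favour, both diene geometries follow from stereospecific events (syn addition, retention in coupling), and on diene stereocontrol this is better than the chosen plan, whose torquoselectivity rests on modest steric preferences. It is also convergent and needs no heating. Against it, A1 is acyclic: the C10–C11 bond, the fourteen-membered ring and the lactone on tertiary O14 are all still to be made, with the diene carried through deprotections, oxidations and a macrocyclisation that must also set the C10=C11 geometry. Carbocupration of an α-branched alkyne with a functionalised alkylcopper is also slow. On structure it solves the diene and postpones both rings; the chosen plan builds the rings first and reveals the diene last with no step after the key step.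

Alternative 2: The cut is C10≡C11. In the forward step diyne A6 is closed with Mo(CC6H4OMe)(OSiPh3)3 to cycloalkyne A5 with loss of but-2-yne A7. In its favour, alkyne metathesis ignores alkenes, a fourteen-membered cycloalkyne is unstrained, and as a ring closure it should be more dependable than the palladium macrocyclisation of the chosen plan. The stereocentres are in place beforehand in both plans, which is equal. Against it, A6 must already contain the trans,cis diene, so that problem is moved, not solved. A5 also lacks C15: a net trans addition of hydrogen to C11 and of a carboxyl carbon to C10 is needed on an alkyne without a nearby directing group, so regiocontrol is doubtful. Several steps follow the key step, against none in the chosen plan.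

Alternative 3: The cut is O–C14. In the forward step the carboxyl of trans-epoxy acid A9 opens the epoxide at the tertiary carbon with inversion (7-exo) to give hydroxy lactone A8, which needs one acetylation. In its favour, the lactone forms on the tertiary carbon without acylating a tertiary alcohol, which is better than step 20 of the chosen plan. One epoxide relays both stereocentres, which is at least equal to chiral pool plus reagent-controlled reduction. Against it, an acid-activated tertiary epoxide in a macrocycle that holds an electron-rich diene invites transannular cation–alkene cyclisation, elimination and loss of inversion. Selective epoxidation of C1=C14 beside the diene is uncertain, and the macrocycle with its diene geometry still has to be built first. Step economy after the key step is close (one step against none); before it, this plan carries the harder burden.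

Key step: step 21

Remarks on the chemistry:
- Cyclobutene compounds 9 to 13 are racemic. From step 12 on, each compound is a pair of diastereomers differing only at C4 and C7 (always cis); one is drawn, and both converge in step 21. The CIP label of C7 changes between vinyl and alkyl stages without any change in space.
- Precursor 30 and target 31 were re-derived atom by atom and are mutually consistent (cis fusion, 1R,14S); no structural correction is needed. Citramalic acid lacks C11, so one homologation (step 11) is added.
- The cyclobutene never carries a formyl group or two alkenyl groups as an isolated intermediate, because such cyclobutenes open or rearrange far below the temperature of step 21. All steps with the C7 vinyl group (6 to 18) run at or below about 40 °C.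

## Route

Step 1
Reactants: 1 4-hydroxybutan-2-one
Product: 2 4-[(tert-butyldimethylsilyl)oxy]butan-2-one
Conditions: TBSCl, imidazole, CH2Cl2, 0 °C to rt
Reagents that add atoms: tert-butyldimethylsilyl chloride, CC(C)(C)[Si](C)(C)Cl
Why: Imidazole-promoted silylation masks the primary hydroxyl so that the ester enolate of step 2 is not quenched; the mild base avoids β-elimination.

Step 2
Reactants: 3 ethyl 3-methylbutanoate; 2 4-[(tert-butyldimethylsilyl)oxy]butan-2-one
Product: 5 ethyl 5-[(tert-butyldimethylsilyl)oxy]-3-hydroxy-3-methyl-2-(propan-2-yl)pentanoate (racemic diastereomer mixture), via lithium ester enolate 4 (not isolated)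
Conditions: LiN(iPr)2, THF, −78 °C; then 2, −78 °C; aq. NH4Cl
Reagents that add atoms: none
Why: Directed aldol addition of a preformed lithium ester enolate to a methyl ketone forms the C4–C7 bond with both future quaternary carbons in place; the diastereomers are irrelevant because both centres become sp2 in step 3.

Step 3
Reactants: 5 ethyl 5-[(tert-butyldimethylsilyl)oxy]-3-hydroxy-3-methyl-2-(propan-2-yl)pentanoate
Product: 7 4-methyl-3-(propan-2-yl)-5,6-dihydro-2H-pyran-2-one, via hydroxy lactone 6 (not isolated)
Conditions: aq. HCl, MeOH, rt; then TsOH·H2O (cat.), PhMe, reflux, Dean–Stark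
Reagents that add atoms: none
Why: Acid removes the silyl group, the δ-hydroxy ester lactonises, and acid-catalysed dehydration of the tertiary β-hydroxyl gives the conjugated tetrasubstituted alkene, as in the dehydration of mevalonolactone-type lactones; any β,γ-isomer should equilibrate into conjugation under the same acid.

Step 4
Reactants: 7 4-methyl-3-(propan-2-yl)-5,6-dihydro-2H-pyran-2-one; 8 acetylene
Product: 9 rac-(1S,6R)-6-methyl-1-(propan-2-yl)-3-oxabicyclo[4.2.0]oct-7-en-2-one
Conditions: hν (medium-pressure Hg lamp, Pyrex), acetone (solvent and sensitiser), C2H2-saturated, −60 °C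
Reagents that add atoms: none
Why: Triplet-sensitised [2+2] photocycloaddition of an α,β-unsaturated δ-lactone to acetylene builds the cyclobutene (C4–C5 and C6–C7 bonds). The six-membered ring enforces cis fusion, placing the C3 and C8 arms on one face, and the lactone keeps the arms chemically distinct.

Step 5
Reactants: 9 rac-(1S,6R)-6-methyl-1-(propan-2-yl)-3-oxabicyclo[4.2.0]oct-7-en-2-one
Product: 10 rac-(1S,6R)-6-methyl-1-(propan-2-yl)-3-oxabicyclo[4.2.0]oct-7-en-2-ol (lactol; anomer mixture)
Conditions: iBu2AlH, CH2Cl2, −78 °C; aq. KNaC4H4O6 work-up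
Reagents that add atoms: none
Why: Lactone-to-lactol reduction stops at the aldehyde level because the tetrahedral aluminate is stable at −78 °C, helped by the neopentyl environment of C8.

Step 6
Reactants: 10 rac-(1S,6R)-6-methyl-1-(propan-2-yl)-3-oxabicyclo[4.2.0]oct-7-en-2-ol
Product: 12 rac-2-[(1R,4S)-4-ethenyl-1-methyl-4-(propan-2-yl)cyclobut-2-en-1-yl]ethan-1-ol, via ring-opened hydroxy aldehyde 11 (not isolated)
Conditions: Ph3PCH3Br, KOtBu (2.5 equiv each), THF, 0 °C to rt
Reagents that add atoms: methyltriphenylphosphonium bromide, C[P+](c1ccccc1)(c1ccccc1)c1ccccc1.[Br-]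
Why: Wittig methylenation of the lactol through its open tautomer installs C9 as a vinyl group on C7 and frees the C2 hydroxyl in one operation. The formyl-substituted cyclobutene exists only in small equilibrium concentration and is consumed as it forms.

Step 7
Reactants: 12 rac-2-[(1R,4S)-4-ethenyl-1-methyl-4-(propan-2-yl)cyclobut-2-en-1-yl]ethan-1-ol
Product: 13 rac-(3S,4R)-3-ethenyl-4-(2-iodoethyl)-4-methyl-3-(propan-2-yl)cyclobut-1-ene
Conditions: I2, PPh3, imidazole, CH2Cl2, 0 °C to rt, dark
Reagents that add atoms: iodine, II
Why: Appel-type iodination of an unhindered primary alcohol (SN2 on the alkoxyphosphonium ion); the alkenes are not touched.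

Step 8
Reactants: 14 (S)-citramalic acid
Product: 15 2-[(4S)-2,2,4-trimethyl-5-oxo-1,3-dioxolan-4-yl]acetic acid
Conditions: Me2C(OMe)2, TsOH·H2O (cat.), acetone, rt
Reagents that add atoms: 2,2-dimethoxypropane, COC(C)(C)OC
Why: Acid-catalysed acetalisation of the α-hydroxy acid unit forms the five-membered dioxolanone in preference to the six-membered alternative, protecting O14 and activating C1 while the C12 carboxyl stays free. The stereocentre is quaternary and cannot epimerise.

Step 9
Reactants: 15 2-[(4S)-2,2,4-trimethyl-5-oxo-1,3-dioxolan-4-yl]acetic acid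
Product: 16 (5S)-5-(2-hydroxyethyl)-2,2,5-trimethyl-1,3-dioxolan-4-one
Conditions: BH3·SMe2, THF, 0 °C to rt; neutral aq. work-up
Reagents that add atoms: none
Why: Borane reduces a free carboxylic acid (through the acyloxyborane) much faster than the dioxolanone carbonyl, giving chemoselective reduction of C12.

Step 10
Reactants: 16 (5S)-5-(2-hydroxyethyl)-2,2,5-trimethyl-1,3-dioxolan-4-one
Product: 17 2-[(4S)-2,2,4-trimethyl-5-oxo-1,3-dioxolan-4-yl]acetaldehyde
Conditions: Dess–Martin periodinane, pyridine, CH2Cl2, 0 °C to rt
Reagents that add atoms: none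
Why: Buffered Dess–Martin oxidation gives the aldehyde without the acid that would translactonise the hydroxyethyl dioxolanone.

Step 11
Reactants: 17 2-[(4S)-2,2,4-trimethyl-5-oxo-1,3-dioxolan-4-yl]acetaldehyde
Product: 18 (5S)-5-(3-methoxyprop-2-en-1-yl)-2,2,5-trimethyl-1,3-dioxolan-4-one (E/Z mixture)
Conditions: MeOCH2PPh3Cl, KN(SiMe3)2, THF, −78 °C; then 17, −78 to 0 °C
Reagents that add atoms: (methoxymethyl)triphenylphosphonium chloride, COC[P+](c1ccccc1)(c1ccccc1)c1ccccc1.[Cl-]
Why: Wittig homologation adds C11 as a methyl enol ether, a masked aldehyde that tolerates organolithium, borane and acylation conditions. At −78 °C the aldehyde reacts far faster than the ring carbonyl.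

Step 12
Reactants: 13 rac-(3S,4R)-3-ethenyl-4-(2-iodoethyl)-4-methyl-3-(propan-2-yl)cyclobut-1-ene; 18 (5S)-5-(3-methoxyprop-2-en-1-yl)-2,2,5-trimethyl-1,3-dioxolan-4-one
Product: 21 (4S)-1-[(1R,4S)-4-ethenyl-1-methyl-4-(propan-2-yl)cyclobut-2-en-1-yl]-4-hydroxy-7-methoxy-4-methylhept-6-en-3-one (plus its (1S,4R)-cyclobutenyl diastereomer), via alkyllithium 19 (not isolated), via lithium hemiketal alkoxide 20 (not isolated)
Conditions: 13, t-BuLi (2.1 equiv), Et2O/pentane, −78 °C; then 18 (1.1 equiv), −78 °C; aq. NH4Cl, −78 °C to rt
Reagents that add atoms: none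
Why: Iodine–lithium exchange gives the primary alkyllithium, which adds once to the dioxolanone carbonyl (C1–C2 bond). The tetrahedral lithium alkoxide persists at −78 °C and collapses only on work-up, releasing acetone and the α-hydroxy ketone, so this is an acyl substitution without over-addition.

Step 13
Reactants: 21 (4S)-1-[(1R,4S)-4-ethenyl-1-methyl-4-(propan-2-yl)cyclobut-2-en-1-yl]-4-hydroxy-7-methoxy-4-methylhept-6-en-3-one
Product: 22 (4S)-1-[(1R,4S)-4-ethenyl-1-methyl-4-(propan-2-yl)cyclobut-2-en-1-yl]-7-methoxy-4-methyl-4-[(triethylsilyl)oxy]hept-6-en-3-one (diastereomer pair)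
Conditions: Et3SiOTf, 2,6-lutidine, CH2Cl2, −78 to 0 °C
Reagents that add atoms: triethylsilyl trifluoromethanesulfonate, CC[Si](CC)(CC)OS(=O)(=O)C(F)(F)F
Why: A silyl triflate with a hindered base silylates the tertiary hydroxyl at low temperature faster than it enolises the ketone. The ether keeps O14 from interfering in the reduction and from forming a lactol with C11 later.

Step 14
Reactants: 22 (4S)-1-[(1R,4S)-4-ethenyl-1-methyl-4-(propan-2-yl)cyclobut-2-en-1-yl]-7-methoxy-4-methyl-4-[(triethylsilyl)oxy]hept-6-en-3-one
Product: 23 (3R,4S)-1-[(1R,4S)-4-ethenyl-1-methyl-4-(propan-2-yl)cyclobut-2-en-1-yl]-7-methoxy-4-methyl-4-[(triethylsilyl)oxy]hept-6-en-3-ol (diastereomer pair)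
Conditions: (S)-2-methyl-CBS-oxazaborolidine (0.3 equiv), catecholborane, PhMe/CH2Cl2, −78 to −40 °C
Reagents that add atoms: none
Why: Corey–Bakshi–Shibata reduction: the (S)-oxazaborolidine binds the ketone with the bulky silylated quaternary C14 side away from the catalyst and delivers hydride to the face that gives the (1R)-carbinol, the same sense as for tert-alkyl ketones (reagent control). Catecholborane at low temperature should not hydroborate the alkenes.

Step 15
Reactants: 23 (3R,4S)-1-[(1R,4S)-4-ethenyl-1-methyl-4-(propan-2-yl)cyclobut-2-en-1-yl]-7-methoxy-4-methyl-4-[(triethylsilyl)oxy]hept-6-en-3-ol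
Product: 24 (3R,4S)-1-[(1R,4S)-4-ethenyl-1-methyl-4-(propan-2-yl)cyclobut-2-en-1-yl]-7-methoxy-4-methyl-4-[(triethylsilyl)oxy]hept-6-en-3-yl acetate (diastereomer pair)
Conditions: Ac2O, pyridine, DMAP (cat.), CH2Cl2, rt
Reagents that add atoms: acetic anhydride, CC(=O)OC(C)=O
Why: DMAP-catalysed acetylation installs the target's acetate early, where it also protects O1 through the remaining steps.

Step 16
Reactants: 24 (3R,4S)-1-[(1R,4S)-4-ethenyl-1-methyl-4-(propan-2-yl)cyclobut-2-en-1-yl]-7-methoxy-4-methyl-4-[(triethylsilyl)oxy]hept-6-en-3-yl acetate
Product: 25 (4S,5R)-7-[(1R,4S)-4-ethenyl-1-methyl-4-(propan-2-yl)cyclobut-2-en-1-yl]-4-methyl-1-oxo-4-[(triethylsilyl)oxy]heptan-5-yl acetate (diastereomer pair)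
Conditions: TsOH·H2O (cat.), acetone/H2O, 0 °C
Reagents that add atoms: water, O
Why: Mild aqueous acid hydrolyses the methyl enol ether (C-protonation, hemiacetal, loss of methanol) to the C11 aldehyde. The hindered tertiary silyl ether and the acetate should survive, and the silyl ether prevents lactol formation.

Step 17
Reactants: 25 (4S,5R)-7-[(1R,4S)-4-ethenyl-1-methyl-4-(propan-2-yl)cyclobut-2-en-1-yl]-4-methyl-1-oxo-4-[(triethylsilyl)oxy]heptan-5-yl acetate
Product: 26 (5S,6R)-1,1-dibromo-8-[(1R,4S)-4-ethenyl-1-methyl-4-(propan-2-yl)cyclobut-2-en-1-yl]-5-methyl-5-[(triethylsilyl)oxy]oct-1-en-6-yl acetate (diastereomer pair)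
Conditions: CBr4, PPh3, Zn, CH2Cl2, rt (reagent formation); then 25, 0 °C to rt
Reagents that add atoms: carbon tetrabromide, BrC(Br)(Br)Br
Why: Corey–Fuchs dibromo-olefination adds C10 with two bromines, one for each of the two carbon–carbon bonds C10 still needs. The zinc variant avoids bromophosphonium by-products that could attack the silyl ether.

Step 18
Reactants: 26 (5S,6R)-1,1-dibromo-8-[(1R,4S)-4-ethenyl-1-methyl-4-(propan-2-yl)cyclobut-2-en-1-yl]-5-methyl-5-[(triethylsilyl)oxy]oct-1-en-6-yl acetate
Product: 28 (1R,4R,7R,14S)-bicyclic (10Z)-10-bromo-alkene: twelve-membered carbocycle C1–C4/C7–C14 cis-fused at C4–C7 to a cyclobut-5-ene and bearing 1-acetoxy + 4-methyl + 7-isopropyl + 14-methyl + 14-triethylsilyloxy (plus 4S,7S diastereomer), via B-alkyl-9-BBN borane 27 (not isolated)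
Conditions: 9-BBN, THF, rt; then slow addition to Pd(dppf)Cl2, AsPh3, Cs2CO3, DMF/THF/H2O, rt to 40 °C, about 0.002 M
Reagents that add atoms: none
Why: 9-BBN hydroborates only the terminal vinyl group (boron on C9); the cyclobutene flanked by two quaternary carbons, the electron-poor dibromoalkene and the ester are inert. In the intramolecular B-alkyl Suzuki–Miyaura coupling, zerovalent palladium inserts faster into the bromine trans to the C12 chain, so C9 is joined trans to C12 and the remaining bromine stays cis to C12 (Z), closing the twelve-membered ring.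

Step 19
Reactants: 28 bicyclic (10Z)-10-bromo-alkene silyl ether
Product: 29 (1R,4R,7R,14S)-bicyclic (10Z)-10-bromo-alkene of step 18 with free 14-hydroxyl (1-acetoxy retained; plus 4S,7S diastereomer)
Conditions: HF·pyridine, pyridine, THF, 0 °C to rt
Reagents that add atoms: none
Why: Buffered fluoride cleaves the tertiary triethylsilyl ether without base, so the neighbouring acetate neither migrates nor hydrolyses.

Step 20
Reactants: 29 bicyclic (10Z)-10-bromo-alkene tertiary alcohol
Product: 30 (1R,4R,7R,14S)-cis-fused cyclobutene lactone acetate: twelve-membered carbocycle C1–C4/C7–C14 with C4–C5=C6–C7 cyclobutene and C10=C11 inside the seven-membered C15(=O)–O14 lactone and 1-acetoxy (plus 4S,7S diastereomer)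
Conditions: Pd(OAc)2, Xantphos, CO (1 atm), NEt3, PhMe/MeCN, 70 °C
Reagents that add atoms: carbon monoxide, [C-]#[O+]
Why: Palladium-catalysed intramolecular alkoxycarbonylation: insertion of zerovalent palladium into the vinyl C–Br bond, CO insertion, and capture of the acyl group by the cis-disposed C14 hydroxyl close the seven-membered unsaturated lactone with retention of alkene geometry. C15 comes from CO, so the tertiary alcohol never has to be acylated by a hindered acid.

Step 21
Reactants: 30 (1R,4R,7R,14S)-cis-fused cyclobutene lactone acetate and its (4S,7S) diastereomer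
Product: 31 target CNP0291129.1: (1R,4E,6E,10Z,14S)-fourteen-membered diene lactone acetate
Conditions: degassed PhMe (0.01 M), BHT (cat.), base-washed sealed tube, 150–165 °C
Reagents that add atoms: none
Why: Heating effects a thermally allowed, concerted four-electron conrotatory electrocyclic opening of the cyclobutene: the C4–C7 σ-bond breaks and becomes the C4=C5 and C6=C7 π-bonds while the old C5=C6 π-bond becomes the central single bond, so the twelve-membered ring grows by two atoms. The closest known reaction type is the thermal opening of cis-fused bicyclo[n.2.0]alkenes to cis,trans-cycloalka-1,3-dienes, which is unimpeded once the large ring has twelve or more members. No ring is closed by cyclisation: the fourteen-membered ring arises purely by scission of the shared σ-bond, and the lactone is a spectator. No stereocentre is created; C4 and C7 become sp2, which is why both diastereomers of 30 give the same 31, and C1 and C14 are untouched. Because C3 and C8 are cis on the four-membered ring, conrotation must turn one outward and the other inward, which fixes the trans,cis pattern; the selectivity still needed is torquoselectivity between the two allowed senses of rotation. In the sense leading to 31, C3 and the isopropyl group rotate outward and the C4 methyl and C8 inward; the other sense would send methyl and C8 outward and C3 and isopropyl inward. The substrate favours the first sense at both termini (a chain outranks methyl for the outward position at C4, and the α-branched isopropyl outranks the unbranched C8 at C7); the two preferences reinforce each other, but each is modest, so the isomer with C3 cis to C6 is the expected minor by-product. The lowest workable temperature is used because the inward methyl and C8 could each donate hydrogen in a 1,5-shift, though both clash in the s-cis conformation that shift requires.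

## Compound list

1 | 4-hydroxybutan-2-one | CC(=O)CCO | starting material
2 | 4-[(tert-butyldimethylsilyl)oxy]butan-2-one | CC(=O)CCO[Si](C)(C)C(C)(C)C | intermediate
3 | ethyl 3-methylbutanoate | CCOC(=O)CC(C)C | starting material
4 | lithium enolate of ethyl 3-methylbutanoate | CCOC(O[Li])=CC(C)C | intermediate (not isolated)
5 | ethyl 5-[(tert-butyldimethylsilyl)oxy]-3-hydroxy-3-methyl-2-(propan-2-yl)pentanoate (racemic, diastereomer mixture) | CCOC(=O)C(C(C)C)C(C)(O)CCO[Si](C)(C)C(C)(C)C | intermediate
6 | 4-hydroxy-4-methyl-3-(propan-2-yl)oxan-2-one | CC(C)C1C(=O)OCCC1(C)O | intermediate (not isolated)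
7 | 4-methyl-3-(propan-2-yl)-5,6-dihydro-2H-pyran-2-one | CC(C)C1=C(C)CCOC1=O | intermediate
8 | acetylene | C#C | starting material
9 | rac-(1S,6R)-6-methyl-1-(propan-2-yl)-3-oxabicyclo[4.2.0]oct-7-en-2-one (cis-fused) | O=C1OCC[C@]2(C)C=C[C@]12C(C)C | intermediate
10 | rac-(1S,6R)-6-methyl-1-(propan-2-yl)-3-oxabicyclo[4.2.0]oct-7-en-2-ol (anomer mixture) | OC1OCC[C@]2(C)C=C[C@]12C(C)C | intermediate
11 | rac-(1S,4R)-4-(2-hydroxyethyl)-4-methyl-1-(propan-2-yl)cyclobut-2-ene-1-carbaldehyde | OCC[C@]1(C)C=C[C@@]1(C=O)C(C)C | intermediate (not isolated)
12 | rac-2-[(1R,4S)-4-ethenyl-1-methyl-4-(propan-2-yl)cyclobut-2-en-1-yl]ethan-1-ol | OCC[C@]1(C)C=C[C@@]1(C=C)C(C)C | intermediate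
13 | rac-(3S,4R)-3-ethenyl-4-(2-iodoethyl)-4-methyl-3-(propan-2-yl)cyclobut-1-ene | ICC[C@]1(C)C=C[C@@]1(C=C)C(C)C | intermediate
14 | (S)-citramalic acid, (2S)-2-hydroxy-2-methylbutanedioic acid | C[C@](O)(CC(=O)O)C(=O)O | starting material
15 | 2-[(4S)-2,2,4-trimethyl-5-oxo-1,3-dioxolan-4-yl]acetic acid | C[C@@]1(CC(=O)O)OC(C)(C)OC1=O | intermediate
16 | (5S)-5-(2-hydroxyethyl)-2,2,5-trimethyl-1,3-dioxolan-4-one | C[C@@]1(CCO)OC(C)(C)OC1=O | intermediate
17 | 2-[(4S)-2,2,4-trimethyl-5-oxo-1,3-dioxolan-4-yl]acetaldehyde | C[C@@]1(CC=O)OC(C)(C)OC1=O | intermediate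
18 | (5S)-5-(3-methoxyprop-2-en-1-yl)-2,2,5-trimethyl-1,3-dioxolan-4-one (E/Z mixture) | C[C@@]1(CC=COC)OC(C)(C)OC1=O | intermediate
19 | {2-[(1R,4S)-4-ethenyl-1-methyl-4-(propan-2-yl)cyclobut-2-en-1-yl]ethyl}lithium (racemic) | [Li]CC[C@]1(C)C=C[C@@]1(C=C)C(C)C | intermediate (not isolated)
20 | lithium alkoxide of the 4-alkyl-4-hydroxy-1,3-dioxolane adduct of 19 and 18 | COC=CC[C@]1(C)OC(C)(C)OC1(O[Li])CC[C@]2(C)C=C[C@@]2(C=C)C(C)C | intermediate (not isolated)
21 | (4S)-1-[(1R,4S)-4-ethenyl-1-methyl-4-(propan-2-yl)cyclobut-2-en-1-yl]-4-hydroxy-7-methoxy-4-methylhept-6-en-3-one (plus (1S,4R)-cyclobutenyl diastereomer) | COC=CC[C@](C)(O)C(=O)CC[C@]1(C)C=C[C@@]1(C=C)C(C)C | intermediate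
22 | (4S)-1-[(1R,4S)-4-ethenyl-1-methyl-4-(propan-2-yl)cyclobut-2-en-1-yl]-7-methoxy-4-methyl-4-[(triethylsilyl)oxy]hept-6-en-3-one (diastereomer pair) | COC=CC[C@](C)(O[Si](CC)(CC)CC)C(=O)CC[C@]1(C)C=C[C@@]1(C=C)C(C)C | intermediate
23 | (3R,4S)-1-[(1R,4S)-4-ethenyl-1-methyl-4-(propan-2-yl)cyclobut-2-en-1-yl]-7-methoxy-4-methyl-4-[(triethylsilyl)oxy]hept-6-en-3-ol (diastereomer pair) | COC=CC[C@](C)(O[Si](CC)(CC)CC)[C@H](O)CC[C@]1(C)C=C[C@@]1(C=C)C(C)C | intermediate
24 | (3R,4S)-1-[(1R,4S)-4-ethenyl-1-methyl-4-(propan-2-yl)cyclobut-2-en-1-yl]-7-methoxy-4-methyl-4-[(triethylsilyl)oxy]hept-6-en-3-yl acetate (diastereomer pair) | COC=CC[C@](C)(O[Si](CC)(CC)CC)[C@H](OC(C)=O)CC[C@]1(C)C=C[C@@]1(C=C)C(C)C | intermediate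
25 | (4S,5R)-7-[(1R,4S)-4-ethenyl-1-methyl-4-(propan-2-yl)cyclobut-2-en-1-yl]-4-methyl-1-oxo-4-[(triethylsilyl)oxy]heptan-5-yl acetate (diastereomer pair) | O=CCC[C@](C)(O[Si](CC)(CC)CC)[C@H](OC(C)=O)CC[C@]1(C)C=C[C@@]1(C=C)C(C)C | intermediate
26 | (5S,6R)-1,1-dibromo-8-[(1R,4S)-4-ethenyl-1-methyl-4-(propan-2-yl)cyclobut-2-en-1-yl]-5-methyl-5-[(triethylsilyl)oxy]oct-1-en-6-yl acetate (diastereomer pair) | BrC(Br)=CCC[C@](C)(O[Si](CC)(CC)CC)[C@H](OC(C)=O)CC[C@]1(C)C=C[C@@]1(C=C)C(C)C | intermediate
27 | B-alkyl-9-borabicyclo[3.3.1]nonane adduct of 26 (boron on C9) | BrC(Br)=CCC[C@](C)(O[Si](CC)(CC)CC)[C@H](OC(C)=O)CC[C@]1(C)C=C[C@@]1(CCB2C3CCCC2CCC3)C(C)C | intermediate (not isolated)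
28 | (1R,4R,7R,14S)-bicyclic (10Z)-10-bromo-alkene silyl ether; twelve-membered carbocycle cis-fused to cyclobutene; 1-OAc, 14-OSiEt3 (plus 4S,7S diastereomer) | CC(=O)O[C@@H]1CC[C@]3(C)C=C[C@]3(C(C)C)CC/C(Br)=C/CC[C@]1(C)O[Si](CC)(CC)CC | intermediate
29 | (1R,4R,7R,14S)-bicyclic (10Z)-10-bromo-alkene tertiary alcohol; 1-OAc, 14-OH (plus 4S,7S diastereomer) | CC(=O)O[C@@H]1CC[C@]3(C)C=C[C@]3(C(C)C)CC/C(Br)=C/CC[C@]1(C)O | intermediate
30 | (1R,4R,7R,14S)-cis-fused cyclobutene lactone acetate, key-step precursor (plus 4S,7S diastereomer) | CC(=O)O[C@@H]1CC[C@]3(C)C=C[C@]3(C(C)C)CCC2=CCC[C@]1(C)OC2=O | intermediate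
31 | CNP0291129.1, (1R,4E,6E,10Z,14S)-fourteen-membered diene lactone acetate | CC(=O)O[C@@H]1CC/C(C)=C/C=C(/C(C)C)CCC2=CCC[C@]1(C)OC2=O | target

## Step count and least certain steps

Total: 21 steps. Longest linear sequence: 17 steps (steps 1–7, then 12–21). The citramalate branch (steps 8–11) has 4 steps and joins at step 12.

Step 21 (key step). The likely failures are insufficient torquoselectivity and, if long heating is needed, competing 1,5-hydrogen migration in the product diene. Both cyclobutene sp3 carbons are quaternary, so one alkyl group must turn inward at each end, which raises the barrier, and the outward preference of isopropyl over a primary chain is small. Fallback: set out from 29 and perform the thermal opening before the lactone exists. Heating 29 under the conditions of step 21 should give the ring-expanded fourteen-membered bromo diene alcohol F1, which lacks the rigid lactone bridge and whose free hydroxyl eases separation of geometric isomers. Carbonylative lactonisation of F1 (Pd(OAc)2, Xantphos, CO, NEt3) then returns to the route at 31.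

Step 20. The tertiary hydroxyl may fail to capture the acylpalladium species in a seven-membered transition state, leading to intermolecular capture, reduction or catalyst decay. Fallback: from 29, hydroxycarbonylation (Pd(OAc)2, dppf, CO, H2O, NEt3) intercepts the acyl species with water to give the seco hydroxy acid F2. Shiina lactonisation (2-methyl-6-nitrobenzoic anhydride, DMAP, NEt3, CH2Cl2, high dilution, rt) then closes the lactone by acyl activation and rejoins the route at 30.

Step 18. Oligomerisation by intermolecular coupling, coupling at the wrong bromine, base-induced dehydrobromination, or slow transmetalation of the alkylborane at the dilution required may intervene; the acetate may also be hydrolysed by the aqueous base. Fallback: from 26, hydroboration–oxidation (9-BBN, then NaBO3) gives the primary alcohol F3, and I2/PPh3/imidazole gives the primary iodide F4. Zinc insertion (Zn, LiCl, THF) gives the alkylzinc iodide F5, used without isolation in a base-free intramolecular Negishi coupling (Pd(PPh3)4, THF/DMF, high dilution), which is likewise selective for the trans bromine. This returns to the route at 28.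

Step 12. Premature 5-exo carbolithiation of the vinyl group by the alkyllithium, or early collapse of the tetrahedral adduct followed by a second addition, may lower the yield, because the alkyllithium is a 5-hexenyl-type species held cis to the alkene. Fallback: from 18, ring opening with EtSH/AlMe3 gives the hydroxy thioester F6, and Et3SiOTf/2,6-lutidine gives the silylated thioester F7. From 13, zinc insertion (Zn, LiCl) gives the alkylzinc iodide F8, which does not cyclise. Fukuyama coupling of F8 with F7 (PdCl2(PPh3)2, PhMe/THF, rt) delivers the ketone directly and rejoins the route at 22.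

Step 4. Energy transfer to the hindered tetrasubstituted chromophore may be inefficient and acetylene is poorly soluble; the strained product may also undergo secondary photoreactions. Fallback: from 7, photocycloaddition with (Z)-1,2-dichloroethene in acetone (a liquid alkene usable in large excess) should give the dichlorocyclobutane lactone F9. Reductive dechlorination with activated Zn (EtOH, warm) then gives the cyclobutene and returns to the route at 9.

## Further compounds

F1 | step 21 | (1R,4E,6E,10Z,14S)-1-acetoxy-10-bromo-14-hydroxy-4,14-dimethyl-7-isopropyl fourteen-membered carbocyclic triene (ring-expanded bromo diene alcohol) | CC(=O)O[C@@H]1CC/C(C)=C/C=C(/C(C)C)CC/C(Br)=C/CC[C@]1(C)O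
F2 | step 20 | seco hydroxy acid: compound 29 with CO2H in place of bromine on C10 (10Z) | CC(=O)O[C@@H]1CC[C@]3(C)C=C[C@]3(C(C)C)CC/C(C(=O)O)=C/CC[C@]1(C)O
F3 | step 18 | primary alcohol: compound 26 with 2-hydroxyethyl in place of ethenyl on C7 | BrC(Br)=CCC[C@](C)(O[Si](CC)(CC)CC)[C@H](OC(C)=O)CC[C@]1(C)C=C[C@@]1(CCO)C(C)C
F4 | step 18 | primary iodide: compound 26 with 2-iodoethyl in place of ethenyl on C7 | BrC(Br)=CCC[C@](C)(O[Si](CC)(CC)CC)[C@H](OC(C)=O)CC[C@]1(C)C=C[C@@]1(CCI)C(C)C
F5 | step 18 | alkylzinc iodide from F4 | BrC(Br)=CCC[C@](C)(O[Si](CC)(CC)CC)[C@H](OC(C)=O)CC[C@]1(C)C=C[C@@]1(CC[Zn]I)C(C)C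
F6 | step 12 | S-ethyl (2S)-2-hydroxy-5-methoxy-2-methylpent-4-enethioate | COC=CC[C@](C)(O)C(=O)SCC
F7 | step 12 | S-ethyl (2S)-5-methoxy-2-methyl-2-[(triethylsilyl)oxy]pent-4-enethioate | COC=CC[C@](C)(O[Si](CC)(CC)CC)C(=O)SCC
F8 | step 12 | alkylzinc iodide from 13 | I[Zn]CC[C@]1(C)C=C[C@@]1(C=C)C(C)C
F9 | step 4 | rac-cis-fused 7,8-dichloro-6-methyl-1-(propan-2-yl)-3-oxabicyclo[4.2.0]octan-2-one (chlorine configurations mixed) | O=C1OCC[C@]2(C)C(Cl)C(Cl)[C@]12C(C)C
A1 | alternative 1 | open-chain diene with acetonide, silyl ether and 4-methoxybenzyl ether | CC(C)(C)[Si](C)(C)OCCCC/C(C(C)C)=C\C=C(C)\CC[C@H]1OC(C)(C)O[C@@]1(C)CCCOCc2ccc(OC)cc2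
A2 | alternative 1 | (E)-alkenyl iodide carrying the acetonide | I/C=C(C)/CC[C@H]1OC(C)(C)O[C@@]1(C)CCCOCc2ccc(OC)cc2
A3 | alternative 1 | 3-methylbut-1-yne | CC(C)C#C
A4 | alternative 1 | 4-(tert-butyldimethylsilyloxy)butylmagnesium bromide | CC(C)(C)[Si](C)(C)OCCCC[Mg]Br
A5 | alternative 2 | fourteen-membered cycloalkyne acetate | CC(=O)O[C@@H]1CC/C(C)=C/C=C(/C(C)C)CCC#CCC[C@]1(C)O
A6 | alternative 2 | acyclic methyl-capped diyne with diene, acetate and tertiary alcohol | CC#CCC/C(C(C)C)=C\C=C(C)\CC[C@@H](OC(C)=O)[C@@](C)(O)CCC#CC
A7 | alternative 2 | but-2-yne | CC#CC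
A8 | alternative 3 | C1-hydroxy lactone (target without the acetyl group) | O[C@@H]1CC/C(C)=C/C=C(/C(C)C)CCC2=CCC[C@]1(C)OC2=O
A9 | alternative 3 | fourteen-membered trans-1,14-epoxy acid | O1[C@H](CC/C(C)=C/C=C(/C(C)C)CC/C(C(O)=O)=C/CC2)[C@]12C
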